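The route rests on reading the α-hydroxy enone of the target backwards: the tertiary carbinol C1, flanked by the C6 ketone that is conjugated with C4=C5 in the six-membered ring, is the ring-enlarged isomer of a 1-acylcyclopent-2-enol. A Sc(OTf)3-mediated acyloin shift moves C2 from C6 to C1 and so forms the C1–C2 bond, the cyclohexenone, the conjugated ketone and the C1 stereocentre in one operation. Its substrate is a cyclopentenol whose carbinol C6 bears the benzoyloxyacetyl side chain (C1, C7) and a hydroxyl cis to the C2 silyl ether, with the C3 benzoate trans to it; it is assembled from (S)-4-hydroxycyclopentenone.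

Key step: step 8

Remark: locants C1–C7 are those of the target carbocycle (C1 carbinol carbon, C2 acetoxy carbon, C3 ring benzoate carbon, C4=C5, C6 ketone carbon, C7 exocyclic methylene) and are kept for the cyclopentene intermediates; O1–O7 are the oxygens on those carbons. Enantiopure (S)-4-hydroxycyclopent-2-en-1-one is taken as purchasable.

Step 1
Reactants: 1 (S)-4-hydroxycyclopent-2-en-1-one
Product: 2 (S)-4-(triethylsilyloxy)cyclopent-2-en-1-one
Conditions: Et3SiCl, imidazole, CH2Cl2, 0 °C
Reagents that add atoms: chlorotriethylsilane, CC[Si](Cl)(CC)CC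
Why: Imidazole-promoted O-silylation of a secondary alcohol leaves the C3 stereocentre untouched and installs a triethylsilyl ether that masks the hydroxyl during the enolate chemistry and can later be removed in the presence of a TBS ether.

Step 2
Reactants: 2 (S)-4-(triethylsilyloxy)cyclopent-2-en-1-one
Product: 4 (4R,5S)-5-hydroxy-4-(triethylsilyloxy)cyclopent-2-en-1-one, via sodium dienolate 3 (not isolated)
Conditions: NaN(SiMe3)2, THF, −78 °C; then 2-(phenylsulfonyl)-3-phenyloxaziridine, −78 °C; AcOH quench at −78 °C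
Reagents that add atoms: 2-(phenylsulfonyl)-3-phenyloxaziridine, O=S(=O)(N1OC1c1ccccc1)c1ccccc1
Why: Kinetic α'-deprotonation gives the cross-conjugated dienolate, which the N-sulfonyloxaziridine hydroxylates (Davis enolate oxidation) on the ring face opposite the neighbouring C3 silyloxy group, so the new C2 hydroxyl is trans to O3, while the sodium counter-ion and the cold acid quench hold back imine addition and silyl shift.

Step 3
Reactants: 4 (4R,5S)-5-hydroxy-4-(triethylsilyloxy)cyclopent-2-en-1-one
Product: 5 (4R,5S)-5-(tert-butyldimethylsilyloxy)-4-(triethylsilyloxy)cyclopent-2-en-1-one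
Conditions: t-BuMe2SiOTf, 2,6-lutidine, CH2Cl2, −78 °C
Reagents that add atoms: tert-butyldimethylsilyl trifluoromethanesulfonate, CC(C)(C)[Si](C)(C)OS(=O)(=O)C(F)(F)F
Why: Silyl triflate O-silylation with a hindered pyridine base at low temperature caps the α-hydroxy ketone without epimerising C2, and the bulky, non-chelating TBS ether is what later steers the carbonyl addition and stays off the metal in the ring enlargement.

Step 4
Reactants: 5 (4R,5S)-5-(tert-butyldimethylsilyloxy)-4-(triethylsilyloxy)cyclopent-2-en-1-one; 6 ethyl vinyl ether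
Product: 8 (1R,4R,5S)-5-(tert-butyldimethylsilyloxy)-1-(1-ethoxyvinyl)-4-(triethylsilyloxy)cyclopent-2-en-1-ol, via 1-ethoxyvinyllithium 7 (not isolated)
Conditions: 6, t-BuLi, THF, −78 → 0 °C; then 5, THF, −78 °C; H2O quench
Reagents that add atoms: ethyl vinyl ether 6 (as its lithio derivative 7), C=COCC
Why: α-Lithiated ethyl vinyl ether is a masked acyl anion that adds 1,2 to the enone carbonyl, and it should enter anti to the adjacent non-chelating C2 silyl ether (Felkin–Anh polar model reinforced by sterics), which places the new C6 hydroxyl cis to O2.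

Step 5
Reactants: 8 (1R,4R,5S)-5-(tert-butyldimethylsilyloxy)-1-(1-ethoxyvinyl)-4-(triethylsilyloxy)cyclopent-2-en-1-ol
Product: 10 1-[(1R,4R,5S)-5-(tert-butyldimethylsilyloxy)-1-hydroxy-4-(triethylsilyloxy)cyclopent-2-en-1-yl]-2-hydroxyethan-1-one, via ethyl hemiketal 9 (not isolated)
Conditions: OsO4 (2 mol %), N-methylmorpholine N-oxide, acetone/H2O, 0 °C
Reagents that add atoms: N-methylmorpholine N-oxide, C[N+]1([O-])CCOCC1; water, O; osmium tetroxide (catalytic oxygen carrier), O=[Os](=O)(=O)=O
Why: Catalytic OsO4/NMO dihydroxylation should take the electron-rich 1,1-disubstituted enol ether far faster than the hindered ring alkene, and the hemiketal so formed collapses with loss of ethanol to the hydroxyacetyl group, the classical way to a dihydroxyacetone side chain, without creating a stereocentre.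

Step 6
Reactants: 10 1-[(1R,4R,5S)-5-(tert-butyldimethylsilyloxy)-1-hydroxy-4-(triethylsilyloxy)cyclopent-2-en-1-yl]-2-hydroxyethan-1-one
Product: 11 1-[(1R,4R,5S)-5-(tert-butyldimethylsilyloxy)-1,4-dihydroxycyclopent-2-en-1-yl]-2-hydroxyethan-1-one
Conditions: PPTS (cat.), MeOH, 0 °C
Reagents that add atoms: none
Why: Acid-catalysed methanolysis cleaves the triethylsilyl ether much faster than the more hindered secondary TBS ether (selective desilylation) and leaves the ketol and all stereocentres alone.

Step 7
Reactants: 11 1-[(1R,4R,5S)-5-(tert-butyldimethylsilyloxy)-1,4-dihydroxycyclopent-2-en-1-yl]-2-hydroxyethan-1-one; 12 benzoyl chloride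
Product: 13 2-[(1R,4R,5S)-4-(benzoyloxy)-5-(tert-butyldimethylsilyloxy)-1-hydroxycyclopent-2-en-1-yl]-2-oxoethyl benzoate
Conditions: BzCl (2.2 equiv), pyridine, CH2Cl2, 0 °C
Reagents that add atoms: benzoyl chloride 12, O=C(Cl)c1ccccc1
Why: Pyridine-mediated acylation esterifies the primary C7 hydroxyl and the secondary allylic C3 hydroxyl, whereas the tertiary C6 hydroxyl, wedged between the ketone and the silyl ether, is too hindered to react at 0 °C.

Step 8
Reactants: 13 2-[(1R,4R,5S)-4-(benzoyloxy)-5-(tert-butyldimethylsilyloxy)-1-hydroxycyclopent-2-en-1-yl]-2-oxoethyl benzoate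
Product: 14 [(1S,5R,6S)-5-(benzoyloxy)-6-(tert-butyldimethylsilyloxy)-1-hydroxy-2-oxocyclohex-3-en-1-yl]methyl benzoate (2-O-TBS-zeylenone)
Conditions: Sc(OTf)3 (20 mol %), 4 Å MS, ClCH2CH2Cl, 50 °C
Reagents that add atoms: none
Why: Sc(OTf)3 binds the C6 hydroxyl and the C1 carbonyl oxygen in a five-membered chelate that holds O6–C6–C1=O1 syn-periplanar, and as C6–O6 gains carbonyl character the C6–C2 bond, aligned with the C1 π* orbital, shifts suprafacially to C1 with retention at C2. The closest known reaction type is the Lewis-acid-promoted α-ketol (acyloin) rearrangement with ring enlargement, as in the D-homoannulation of 17-hydroxy-20-keto steroids and the conversion of 1-acylcycloalkanols into 2-hydroxycycloalkanones. The six-membered ring is closed not by a cyclisation but by this 1,2-shift, which inserts C1 between C6 and C2 of the five-membered ring, so no ring-closure classification applies. The C1 stereocentre is controlled by the C6 configuration relayed through the chelate: with O1 eclipsing O6, C2 can only reach the carbonyl face that leaves the new hydroxyl cis to the C2 silyl ether and the benzoyloxymethyl group trans to it, and the poorly coordinating TBS ether keeps the metal on O6 and O1. The selectivity needed is migration of C2 in place of alkenyl C5, and it is secured thermodynamically, because the shifts are reversible and only the C2 shift gives a strain-free ring whose C6 ketone is conjugated with C4=C5. A first shift of C5 is not a dead end, since that deconjugated ketol can revert or, through a second chelate-controlled shift of C7, arrive at the same enone with the same C1 configuration.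

Step 9
Reactants: 14 [(1S,5R,6S)-5-(benzoyloxy)-6-(tert-butyldimethylsilyloxy)-1-hydroxy-2-oxocyclohex-3-en-1-yl]methyl benzoate
Product: 15 zeylenone, [(1S,5R,6S)-5-(benzoyloxy)-1,6-dihydroxy-2-oxocyclohex-3-en-1-yl]methyl benzoate
Conditions: HF·pyridine, pyridine, THF, 0 °C → rt
Reagents that add atoms: none
Why: Fluoride-driven Si–O cleavage with pyridine-buffered HF removes the TBS ether under mildly acidic conditions in which the benzoates should neither migrate nor eliminate, as they might with basic fluoride sources, and no stereocentre is touched.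

Step 10
Reactants: 15 zeylenone; 16 acetic anhydride
Product: 17 2-O-acetylzeylenone, [(1S,5R,6S)-6-acetoxy-5-(benzoyloxy)-1-hydroxy-2-oxocyclohex-3-en-1-yl]methyl benzoate
Conditions: Ac2O, pyridine, DMAP (cat.), CH2Cl2, 0 °C
Reagents that add atoms: acetic anhydride 16, CC(=O)OC(C)=O
Why: DMAP-catalysed acetylation is selective for the secondary C2 hydroxyl because the tertiary C1 hydroxyl is far less reactive, and the mild base at 0 °C avoids elimination towards an arene.

Compound list
1 | (S)-4-hydroxycyclopent-2-en-1-one | O=C1C=C[C@@H](O)C1 | starting material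
2 | (S)-4-(triethylsilyloxy)cyclopent-2-en-1-one | O=C1C=C[C@@H](O[Si](CC)(CC)CC)C1 | intermediate
3 | sodium (3R)-3-(triethylsilyloxy)cyclopenta-1,4-dien-1-olate | [Na+].[O-]C1=C[C@H](O[Si](CC)(CC)CC)C=C1 | intermediate
4 | (4R,5S)-5-hydroxy-4-(triethylsilyloxy)cyclopent-2-en-1-one | O=C1C=C[C@@H](O[Si](CC)(CC)CC)[C@@H]1O | intermediate
5 | (4R,5S)-5-(tert-butyldimethylsilyloxy)-4-(triethylsilyloxy)cyclopent-2-en-1-one | O=C1C=C[C@@H](O[Si](CC)(CC)CC)[C@@H]1O[Si](C)(C)C(C)(C)C | intermediate
6 | ethyl vinyl ether | C=COCC | starting material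
7 | 1-ethoxyvinyllithium | [Li]C(=C)OCC | intermediate
8 | (1R,4R,5S)-5-(tert-butyldimethylsilyloxy)-1-(1-ethoxyvinyl)-4-(triethylsilyloxy)cyclopent-2-en-1-ol | C=C(OCC)[C@@]1(O)C=C[C@@H](O[Si](CC)(CC)CC)[C@@H]1O[Si](C)(C)C(C)(C)C | intermediate
9 | (1R,4R,5S)-5-(tert-butyldimethylsilyloxy)-1-(1-ethoxy-1,2-dihydroxyethyl)-4-(triethylsilyloxy)cyclopent-2-en-1-ol (ethyl hemiketal, both epimers at the hemiketal carbon) | CCOC(O)(CO)[C@@]1(O)C=C[C@@H](O[Si](CC)(CC)CC)[C@@H]1O[Si](C)(C)C(C)(C)C | intermediate
10 | 1-[(1R,4R,5S)-5-(tert-butyldimethylsilyloxy)-1-hydroxy-4-(triethylsilyloxy)cyclopent-2-en-1-yl]-2-hydroxyethan-1-one | O=C(CO)[C@@]1(O)C=C[C@@H](O[Si](CC)(CC)CC)[C@@H]1O[Si](C)(C)C(C)(C)C | intermediate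
11 | 1-[(1R,4R,5S)-5-(tert-butyldimethylsilyloxy)-1,4-dihydroxycyclopent-2-en-1-yl]-2-hydroxyethan-1-one | O=C(CO)[C@@]1(O)C=C[C@@H](O)[C@@H]1O[Si](C)(C)C(C)(C)C | intermediate
12 | benzoyl chloride | O=C(Cl)c1ccccc1 | starting material
13 | 2-[(1R,4R,5S)-4-(benzoyloxy)-5-(tert-butyldimethylsilyloxy)-1-hydroxycyclopent-2-en-1-yl]-2-oxoethyl benzoate | O=C(COC(=O)c1ccccc1)[C@@]1(O)C=C[C@@H](OC(=O)c2ccccc2)[C@@H]1O[Si](C)(C)C(C)(C)C | intermediate
14 | [(1S,5R,6S)-5-(benzoyloxy)-6-(tert-butyldimethylsilyloxy)-1-hydroxy-2-oxocyclohex-3-en-1-yl]methyl benzoate | CC(C)(C)[Si](C)(C)O[C@H]1[C@H](OC(=O)c2ccccc2)C=CC(=O)[C@]1(O)COC(=O)c1ccccc1 | intermediate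
15 | zeylenone, [(1S,5R,6S)-5-(benzoyloxy)-1,6-dihydroxy-2-oxocyclohex-3-en-1-yl]methyl benzoate | O[C@H]1[C@H](OC(=O)c2ccccc2)C=CC(=O)[C@]1(O)COC(=O)c1ccccc1 | intermediate
16 | acetic anhydride | CC(=O)OC(C)=O | starting material
17 | 2-O-acetylzeylenone, [(1S,5R,6S)-6-acetoxy-5-(benzoyloxy)-1-hydroxy-2-oxocyclohex-3-en-1-yl]methyl benzoate | CC(=O)O[C@H]1[C@H](OC(=O)c2ccccc2)C=CC(=O)[C@]1(O)COC(=O)c1ccccc1 | target

Total step count: 10
Longest linear sequence: 10 steps (1 → 17)

Steps most likely to fail

Step 8. The alkenyl carbon C5 may shift faster than C2, and the mixture may not funnel to the conjugated enone before the Lewis acid ionises the allylic benzoate or moves a benzoyl group to the tertiary hydroxyl. The fallback takes the esters out of the shift. It sets out from 10, whose primary hydroxyl is silylated (Et3SiCl, imidazole, CH2Cl2, 0 °C) to give tris-silyl ketol F1. Heating this with Al(OtBu)3 in toluene at 80 °C uses the covalent aluminium alkoxide chelate of the classical D-homoannulation, and an ester-free substrate should tolerate the long equilibration, giving ring-enlarged tris-silyl ether F2. PPTS in MeOH then removes both triethylsilyl groups to give triol F3, and benzoylation of its primary and secondary allylic hydroxyls (BzCl, pyridine, 0 °C) comes back to the route at 14.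

Step 4. The basic vinyllithium may remove the C2 proton, with loss of the C3 silanolate, instead of adding. The acid-labile enol ether adduct may be lost on isolation, or facial control may erode. The fallback delivers the two-carbon unit as a plain vinyl group from a weakly basic organocerium and raises its oxidation level afterwards. It sets out from 5: CH2=CHMgBr/CeCl3 (THF, −78 °C) should give vinyl carbinol F4, and OsO4/NMO should dihydroxylate the unhindered terminal alkene to side-chain diol F5. BzCl with 2,4,6-collidine at −20 °C benzoylates the primary hydroxyl to give primary benzoate F6, and Dess–Martin periodinane oxidises the remaining secondary hydroxyl to give keto benzoate F7. PPTS in MeOH frees the C3 hydroxyl to give hydroxy keto benzoate F8, and BzCl/pyridine comes back to the route at 13.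

Step 2. The dienolate may add to the sulfonimine by-product, the C3 silyl group may shift to the new alkoxide, or silanolate may be expelled from the dienolate. The fallback is a Rubottom oxidation through a neutral diene, which avoids any metal dienolate or alkoxide. It sets out from 2: soft enolisation with t-BuMe2SiOTf/Et3N (CH2Cl2, −78 → 0 °C) gives silyl dienol ether F9, which is kept cold and treated at once with mCPBA/NaHCO3 (CH2Cl2, −20 °C). Epoxidation anti to the C3 silyl ether and the usual 1,4-silyl transfer of the silyloxy epoxide should give the α-silyloxy ketone directly, so the route is rejoined at 5 without passing through 4.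

Further compounds
F1 | step 8 | 1-[(1R,4R,5S)-5-(tert-butyldimethylsilyloxy)-1-hydroxy-4-(triethylsilyloxy)cyclopent-2-en-1-yl]-2-(triethylsilyloxy)ethan-1-one | O=C(CO[Si](CC)(CC)CC)[C@@]1(O)C=C[C@@H](O[Si](CC)(CC)CC)[C@@H]1O[Si](C)(C)C(C)(C)C
F2 | step 8 | (4R,5S,6S)-5-(tert-butyldimethylsilyloxy)-6-hydroxy-4-(triethylsilyloxy)-6-[(triethylsilyloxy)methyl]cyclohex-2-en-1-one | CC(C)(C)[Si](C)(C)O[C@H]1[C@H](O[Si](CC)(CC)CC)C=CC(=O)[C@]1(O)CO[Si](CC)(CC)CC
F3 | step 8 | (4R,5S,6S)-5-(tert-butyldimethylsilyloxy)-4,6-dihydroxy-6-(hydroxymethyl)cyclohex-2-en-1-one | CC(C)(C)[Si](C)(C)O[C@H]1[C@H](O)C=CC(=O)[C@]1(O)CO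
F4 | step 4 | (1R,4R,5S)-5-(tert-butyldimethylsilyloxy)-4-(triethylsilyloxy)-1-vinylcyclopent-2-en-1-ol | C=C[C@@]1(O)C=C[C@@H](O[Si](CC)(CC)CC)[C@@H]1O[Si](C)(C)C(C)(C)C
F5 | step 4 | 1-[(4R,5S)-5-(tert-butyldimethylsilyloxy)-1-hydroxy-4-(triethylsilyloxy)cyclopent-2-en-1-yl]ethane-1,2-diol (ring hydroxyl cis to the O2 silyl ether; both epimers at the side-chain carbinol) | OCC(O)[C@@]1(O)C=C[C@@H](O[Si](CC)(CC)CC)[C@@H]1O[Si](C)(C)C(C)(C)C
F6 | step 4 | 2-[(4R,5S)-5-(tert-butyldimethylsilyloxy)-1-hydroxy-4-(triethylsilyloxy)cyclopent-2-en-1-yl]-2-hydroxyethyl benzoate (ring hydroxyl cis to the O2 silyl ether) | O=C(OCC(O)[C@@]1(O)C=C[C@@H](O[Si](CC)(CC)CC)[C@@H]1O[Si](C)(C)C(C)(C)C)c1ccccc1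
F7 | step 4 | 2-[(1R,4R,5S)-5-(tert-butyldimethylsilyloxy)-1-hydroxy-4-(triethylsilyloxy)cyclopent-2-en-1-yl]-2-oxoethyl benzoate | O=C(COC(=O)c1ccccc1)[C@@]1(O)C=C[C@@H](O[Si](CC)(CC)CC)[C@@H]1O[Si](C)(C)C(C)(C)C
F8 | step 4 | 2-[(1R,4R,5S)-5-(tert-butyldimethylsilyloxy)-1,4-dihydroxycyclopent-2-en-1-yl]-2-oxoethyl benzoate | O=C(COC(=O)c1ccccc1)[C@@]1(O)C=C[C@@H](O)[C@@H]1O[Si](C)(C)C(C)(C)C
F9 | step 2 | tert-butyldimethyl{[(3R)-3-(triethylsilyloxy)cyclopenta-1,4-dien-1-yl]oxy}silane | CC(C)(C)[Si](C)(C)OC1=C[C@H](O[Si](CC)(CC)CC)C=C1
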